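## Analysis of the target

The target 25 is an achiral 2-arylbenzofuran. Benzene ring A and furan ring B form a benzofuran that carries hydroxyls at C4 and C6 and a 1,1-dimethylallyl (2-methylbut-3-en-2-yl) group at C7. Benzofuran C2 is bonded to C5 of a 7-hydroxy-2,2-dimethylchroman (arene ring C fused to dihydropyran ring D). There is no stereocentre, so every problem is one of constitution: which carbon and which oxygen of two polyoxygenated arenes carry what.

The sensitive groups are:
- three free phenols on electron-rich rings, prone to oxidation under base;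
- the monosubstituted alkene of the 1,1-dimethylallyl group, which cannot survive hydrogenation and sits ortho to the C6 hydroxyl, so acid can close a dihydrofuran onto it;
- the electron-rich benzofuran itself.

Ring C is the hard part. Chroman C8a (oxygen), C4a (carbon C4) and C5 (bond to the benzofuran) are three contiguous substituted positions on a resorcinol-type ring, a pattern that ordinary electrophilic substitution does not deliver. Ring A adds a second problem: a phloroglucinol whose three oxygens must be told apart and which needs a quaternary carbon between two of them.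

The strategy rests on one feature. Chroman C4a is ortho both to C8a, which bears the ring oxygen O1, and to C5. C4 can therefore travel on O1 as a 1,1-dimethylpropargyl ether and be handed to C4a by a [3,3] shift, provided C5 carries a carboxyl group that steers the shift toward itself and later becomes furan C2.

## Retrosynthetic reasoning

**25 to 24.** The three phenols are unmasked last from the tris(triisopropylsilyl) ether 24. Silyl ethers are chosen because their removal by fluoride needs neither hydrogen (which would reduce the alkene) nor strong acid (which would cyclise the C6 hydroxyl onto the alkene).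

**24 to 23.** The furan is cut at C2=C3. If C2 is a carboxyl carbon, the bond from C2 to the crowded chroman C5 never has to be made by cross-coupling. The forward reaction is a reductive coupling of the aldehyde and aryl ester carbonyls of 23; it must remove both oxygens without touching the isolated alkene or the silyl ethers.

**23 to 13 and 21.** The ester O1–C2 bond is cut, giving the chroman acid 13 (used as acid chloride 22) and the salicylaldehyde 21. This makes the route convergent with two halves of similar size. The forward reaction must acylate a hydroxyl that is hydrogen-bonded to the aldehyde and flanked by a quaternary carbon.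

**21 to 19, 17, 15 and 14.** The aldehyde carbon (future C3) is removed from the only free position ortho to the hydroxyl of 19. The bond from the ring to the quaternary carbon is then cut back to the prenyl ether 17 (made from 15 and 16). A [3,3] shift turns the O-bound 3-methylbut-2-enyl group into the inverted C-bound isomer on the neighbouring carbon. Because 17 is symmetric about the ether oxygen, both ortho carbons are the same and no regiochemical question arises. The oxygen set free is exactly the one that must lie next to C7 in the furan. Phenol 15 comes from 14 by silylating two of three identical hydroxyls.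

**13 to 11, 10 and 9.** The silyl ether of 13 is introduced only after the methyl ester has been hydrolysed to 11, since hydroxide would cleave an aryl silyl ether. Phenol ester 10 comes from chromene 9 by one hydrogenation that saturates C3–C4 and removes the benzyl group. It is placed here because no other alkene exists yet in the synthesis.

**9 to 5 (key disconnection).** The C4a–C4 bond is cut and C4 is returned to the ring oxygen, giving the aryl 1,1-dimethylpropargyl ether 5. This is the only bond of ring C that is hard to make directly; the rearrangement makes it at the hindered carbon beside the carboxyl group and closes ring D in the same operation through 6, 7 and 8. The forward reaction must choose the ortho carbon next to the ester over the one between the two oxygens.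

**5 to 3 and 4; 3 to 1 and 2.** The tertiary propargyl ether is cut at O–C, giving phenol 3 and chloride 4. Phenol 3 is the mono-benzyl ether of the symmetric diol 1, made with 2. The precursor of the key step is thus two steps from commercial materials.

## Alternatives that were turned down

**Alternative 1:** The furan is disconnected at C3–C3a. In the forward direction a Lewis acid ionises the dimethyl acetal A2, an α-aryloxy arylacetaldehyde acetal. The oxocarbenium carbon is attacked by the one free ortho carbon of the aryl ether, and loss of the second alkoxy group gives the aromatic furan A1, which is the same compound as 24.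
- For: the closure site is unambiguous, no formyl group is needed on ring A, and the ring is very nucleophilic. On closeness to the target it equals the chosen route, since A1 is one desilylation away.
- Against: the closure needs acid on a substrate with a tertiary allyl group on an electron-rich arene (ipso protonation with loss or migration of that group, cation–alkene chemistry), three aryl silyl ethers and a doubly activated benzylic C–O bond that can ionise or allow a 1,2-aryl shift. Making A2 requires the hindered phenol 19 to displace a leaving group at a branched secondary benzylic carbon, which is sterically worse than the acylation of step 11, and the chroman half needs one more carbon than an acid.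
- Comparison: it leaves the construction of ring C and ring D unsolved and puts its risk at the end, on fully elaborated material. The chosen strategy closes the furan under reductive, non-protic conditions and places its main risk at step 3 on cheap material.

**Alternative 2:** Arene ring C is built by forming chroman C8a–C8 and C6–C7 in a Danheiser benzannulation of cyclobutenone A4 with silyloxyalkyne A5. Four-electron ring opening, [2+2] addition to the alkyne, a second ring opening and six-electron closure give phenol A3, whose hydroxyl and ortho prenyl group would then be closed to ring D.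
- For: on regiochemistry of ring C it is stronger than the chosen strategy. Every substituent position is fixed by construction and no ortho/ortho competition exists.
- Against: A4 already contains the complete benzofuran with its 1,1-dimethylallyl group, so the furan problem is not avoided, only moved earlier. A4 itself needs several steps (a cyclobutenone carrying a heteroaryl group and an α-prenyl group). The thermolysis exposes two alkenes and an electron-rich benzofuran to ketene intermediates. Closing ring D from A3 needs acid in the presence of the 1,1-dimethylallyl group.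
- Comparison: the chosen strategy takes ring C from a commercial arene, relies on two concordant directing effects instead of de novo ring synthesis, and finishes ring D before any acid- or hydrogen-sensitive alkene is present. It is several steps shorter.

**Alternative 3:** Ring D is disconnected at C4–C3 and O1–C2. Dehydration of salicyl alcohol A7 gives the ortho-quinone methide A9, which adds 2-methylpropene A8 in an inverse-demand [4+2] cycloaddition to give bromochroman A6.
- For: the chroman is formed saturated, so no hydrogenation is needed, and the sense of addition is fixed by polarity. The C5 bromide is a direct handle for cross-coupling to a C2-metalated benzofuran; on that point of convergence it is stronger than the chosen route.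
- Against: A8 is a gas and only a weakly activated partner, so the quinone methide can dimerise or oligomerise instead. A7 needs its own regiodefined synthesis, with the hydroxymethyl group between hydroxyl and bromine. The C7 methyl ether of A6 must later be cleaved under conditions that also threaten the tertiary alkyl aryl ether of ring D and, if done late, the 1,1-dimethylallyl group. The benzofuran partner still has to be made separately.
- Comparison: the chosen strategy uses a unimolecular cascade with no gaseous reagent, removes its benzyl group in the same hydrogenation that saturates ring D, and lets the carboxyl carbon serve twice, as regiocontrol element and as furan C2.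

Key step: step 3

Assumption: the target has no stereocentre, so the transient chiral dienones 6 and 18 form as racemates of no consequence and no stereocontrol is needed.

## Route

Step 1
Reactants: 1 methyl 3,5-dihydroxybenzoate; 2 benzyl bromide
Product: 3 methyl 3-(benzyloxy)-5-hydroxybenzoate
Conditions: 2 (1.0 equiv), K2CO3 (1.0 equiv), DMF, rt
Reagents that add atoms: none
Why: Williamson etherification under statistical control; the two hydroxyls of 1 are equivalent, so the mono-ether should form beside the bis-ether and unchanged 1, which differ by one free hydroxyl each and should be separable.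

Step 2
Reactants: 3 methyl 3-(benzyloxy)-5-hydroxybenzoate; 4 3-chloro-3-methylbut-1-yne
Product: 5 methyl 3-(benzyloxy)-5-[(2-methylbut-3-yn-2-yl)oxy]benzoate
Conditions: CuCl2·2H2O (cat.), DBU, MeCN, 0 °C to rt
Reagents that add atoms: none
Why: Copper-catalysed propargylic substitution; the copper acetylide of 4 ionises to an allenylidene-type electrophile that the phenoxide attacks at the tertiary carbon, giving the hindered tertiary ether that a plain SN2 reaction could not give, and the ester makes the phenol acidic enough for DBU.

Step 3
Reactants: 5 methyl 3-(benzyloxy)-5-[(2-methylbut-3-yn-2-yl)oxy]benzoate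
Product: 9 methyl 7-(benzyloxy)-2,2-dimethyl-2H-chromene-5-carboxylate, via allenyl dienone 6 (not isolated), via allenyl phenol 7 (not isolated), via quinone methide 8 (not isolated)
Conditions: PhNEt2, 190 °C, Ar, sealed tube
Reagents that add atoms: none
Why: Heating 5 should induce a concerted [3,3] sigmatropic shift in which the alkyne terminus bonds to the ring carbon that lies ortho to the ether oxygen and next to the ester (the C4a–C4 bond) while the O–C(CH3)2 bond breaks, giving allenyl dienone 6. Dienone 6 enolises to phenol 7, and a 1,5-hydrogen shift from the hydroxyl to the central allene carbon gives the (Z)-configured ortho-quinone methide 8. Compound 8 closes ring D by a thermal disrotatory oxa-6π electrocyclisation between the carbonyl oxygen and the dimethyl-substituted diene terminus, a six-membered closure that restores aromaticity. The closest known reaction type is the thermal rearrangement of aryl 1,1-dimethylpropargyl ethers to 2,2-dimethyl-2H-chromenes. No stereocentre is formed, since the one in 6 is lost on enolisation. The selectivity needed is between the two ortho carbons: the meta ester, an acceptor, favours migration to the carbon next to itself, and the meta benzyloxy group, a donor, favours the carbon para to itself, and these are the same carbon. The competing carbon lies between two oxygen substituents and is favoured by neither effect. The gem-dialkyl effect of the two methyl groups speeds the shift, and the basic solvent suppresses acid-catalysed side reactions of the chromene.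

Step 4
Reactants: 9 methyl 7-(benzyloxy)-2,2-dimethyl-2H-chromene-5-carboxylate
Product: 10 methyl 7-hydroxy-2,2-dimethylchroman-5-carboxylate
Conditions: H2 (1 atm), 10% Pd/C, EtOAc/MeOH, rt
Reagents that add atoms: none
Why: Heterogeneous hydrogenation should saturate the styrene-type C3–C4 alkene and hydrogenolyse the benzyl ether in one operation, while the aromatic ester and the chroman ether are inert; no other alkene is present at this stage.

Step 5
Reactants: 10 methyl 7-hydroxy-2,2-dimethylchroman-5-carboxylate
Product: 11 7-hydroxy-2,2-dimethylchroman-5-carboxylic acid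
Conditions: LiOH·H2O, THF/MeOH/H2O, 50 °C, Ar; then aq. HCl to pH 3
Reagents that add atoms: lithium hydroxide, [Li+].[OH-]
Why: Saponification by acyl–oxygen cleavage; the ortho substituent slows but does not block attack at the ester, hence gentle heating, and argon protects the phenoxide from air.

Step 6
Reactants: 11 7-hydroxy-2,2-dimethylchroman-5-carboxylic acid
Product: 13 2,2-dimethyl-7-(triisopropylsilyloxy)chroman-5-carboxylic acid, via bis-silylated ester 12 (not isolated)
Conditions: TIPSCl (2.3 equiv), imidazole, DMF, rt; then K2CO3 (1.0 equiv), MeOH/THF/H2O, 0 °C; cold dilute aq. HCl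
Reagents that add atoms: chlorotriisopropylsilane, CC(C)[Si](Cl)(C(C)C)C(C)C
Why: Silylation of phenol and acid followed by selective solvolysis of the far more labile silyl ester with carbonate at 0 °C, which should leave the aryl triisopropylsilyl ether; placing this after step 5 avoids exposing an aryl silyl ether to hot hydroxide.

Step 7
Reactants: 14 phloroglucinol
Product: 15 3,5-bis(triisopropylsilyloxy)phenol
Conditions: TIPSCl (2.0 equiv), imidazole, DMF, 0 °C to rt
Reagents that add atoms: chlorotriisopropylsilane, CC(C)[Si](Cl)(C(C)C)C(C)C
Why: Statistical silylation of two of three equivalent hydroxyls; the mono-, bis- and tris-ethers differ by one free hydroxyl each and should be separable, and the bulk of the silyl group slows the third silylation.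

Step 8
Reactants: 15 3,5-bis(triisopropylsilyloxy)phenol; 16 3-methylbut-2-en-1-ol
Product: 17 1-[(3-methylbut-2-en-1-yl)oxy]-3,5-bis(triisopropylsilyloxy)benzene
Conditions: PPh3, DIAD, THF, 0 °C to rt
Reagents that add atoms: none
Why: Mitsunobu etherification at the primary allylic carbon of 16 under neutral conditions; it avoids the C-alkylation that phloroglucinol-type phenoxides undergo with allylic halides and any base-induced silyl loss.

Step 9
Reactants: 17 1-[(3-methylbut-2-en-1-yl)oxy]-3,5-bis(triisopropylsilyloxy)benzene
Product: 19 2-(2-methylbut-3-en-2-yl)-3,5-bis(triisopropylsilyloxy)phenol, via ortho dienone 18 (not isolated)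
Conditions: PhNEt2, 175 °C, Ar
Reagents that add atoms: none
Why: Aromatic Claisen rearrangement; a chair-like [3,3] shift bonds the dimethyl-substituted alkene terminus to the ortho carbon and inverts the allyl unit, and dienone 18 enolises, helped by the amine solvent, to 19. The two ortho carbons are equivalent by symmetry and each bears a hydrogen, so rearomatisation should outrun a second shift to the para carbon.

Step 10
Reactants: 19 2-(2-methylbut-3-en-2-yl)-3,5-bis(triisopropylsilyloxy)phenol
Product: 21 2-hydroxy-3-(2-methylbut-3-en-2-yl)-4,6-bis(triisopropylsilyloxy)benzaldehyde, via salicyl alcohol 20 (not isolated)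
Conditions: MgCl2, Et3N, (CH2O)n, MeCN, reflux; then aq. citric acid
Reagents that add atoms: paraformaldehyde (formaldehyde), C=O
Why: Magnesium-mediated ortho-formylation; the magnesium phenoxide delivers formaldehyde to the ortho carbon within a chelate and the benzylic alkoxide of 20 is oxidised to the aldehyde by hydride transfer to a second formaldehyde. Only one ortho position is free, the para position is not attacked by this mechanism, and ortho-tert-alkyl phenols are good substrates.

Step 11
Reactants: 13 2,2-dimethyl-7-(triisopropylsilyloxy)chroman-5-carboxylic acid; 21 2-hydroxy-3-(2-methylbut-3-en-2-yl)-4,6-bis(triisopropylsilyloxy)benzaldehyde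
Product: 23 2-formyl-6-(2-methylbut-3-en-2-yl)-3,5-bis(triisopropylsilyloxy)phenyl 2,2-dimethyl-7-(triisopropylsilyloxy)chroman-5-carboxylate, via acid chloride 22 (not isolated)
Conditions: 13, (COCl)2, DMF (cat.), CH2Cl2, 0 °C to rt, evaporate; then 21, Et3N, DMAP (cat.), CH2Cl2, 0 °C to rt
Reagents that add atoms: none
Why: Acid chloride formation through a Vilsmeier-type chloroiminium species, then DMAP-catalysed O-acylation; 21 has a single free hydroxyl, and although it is hydrogen-bonded to the aldehyde and flanked by the quaternary carbon, the acylpyridinium ion should be reactive enough, as it is for other 3-tert-alkyl salicylaldehydes.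

Step 12
Reactants: 23 2-formyl-6-(2-methylbut-3-en-2-yl)-3,5-bis(triisopropylsilyloxy)phenyl 2,2-dimethyl-7-(triisopropylsilyloxy)chroman-5-carboxylate
Product: 24 2-[2,2-dimethyl-7-(triisopropylsilyloxy)chroman-5-yl]-7-(2-methylbut-3-en-2-yl)-4,6-bis(triisopropylsilyloxy)-1-benzofuran
Conditions: TiCl3, Zn dust, DME, reflux, slow addition of 23
Reagents that add atoms: none
Why: Intramolecular McMurry-type oxo-ester coupling; low-valent titanium from TiCl3 and Zn reduces the aldehyde to a titanium-bound ketyl that adds to the neighbouring ester carbonyl, and deoxygenation of the titanium diolate gives the C2=C3 bond of the aromatic furan. Slow addition should keep intermolecular pinacol coupling down, and the isolated alkene and the silyl ethers are inert to the reagent.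

Step 13
Reactants: 24 2-[2,2-dimethyl-7-(triisopropylsilyloxy)chroman-5-yl]-7-(2-methylbut-3-en-2-yl)-4,6-bis(triisopropylsilyloxy)-1-benzofuran
Product: 25 2-(7-hydroxy-2,2-dimethylchroman-5-yl)-7-(2-methylbut-3-en-2-yl)-1-benzofuran-4,6-diol
Conditions: TBAF, AcOH, THF, 0 °C to rt, Ar
Reagents that add atoms: none
Why: Fluoride-induced cleavage of the three aryl Si–O bonds, driven by the Si–F bond; acetic acid buffers the phenoxides, so the electron-rich triphenol should be neither oxidised nor exposed to strong acid that could close the C6 hydroxyl onto the neighbouring alkene.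

## Compound list

1 | methyl 3,5-dihydroxybenzoate | COC(=O)c1cc(O)cc(O)c1 | starting material
2 | benzyl bromide | BrCc1ccccc1 | starting material
3 | methyl 3-(benzyloxy)-5-hydroxybenzoate | COC(=O)c1cc(O)cc(OCc2ccccc2)c1 | intermediate
4 | 3-chloro-3-methylbut-1-yne | CC(C)(Cl)C#C | starting material
5 | methyl 3-(benzyloxy)-5-[(2-methylbut-3-yn-2-yl)oxy]benzoate | COC(=O)c1cc(OCc2ccccc2)cc(OC(C)(C)C#C)c1 | intermediate
6 | methyl 3-(benzyloxy)-6-(3-methylbuta-1,2-dien-1-yl)-5-oxocyclohexa-1,3-diene-1-carboxylate (racemic) | COC(=O)C1=CC(OCc2ccccc2)=CC(=O)C1C=C=C(C)C | intermediate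
7 | methyl 5-(benzyloxy)-3-hydroxy-2-(3-methylbuta-1,2-dien-1-yl)benzoate | COC(=O)c1cc(OCc2ccccc2)cc(O)c1C=C=C(C)C | intermediate
8 | methyl (6Z)-3-(benzyloxy)-6-(3-methylbut-2-en-1-ylidene)-5-oxocyclohexa-1,3-diene-1-carboxylate | CC(C)=C/C=C1\C(=O)C=C(OCc2ccccc2)C=C1C(=O)OC | intermediate
9 | methyl 7-(benzyloxy)-2,2-dimethyl-2H-chromene-5-carboxylate | COC(=O)c1cc(OCc2ccccc2)cc2c1C=CC(C)(C)O2 | intermediate
10 | methyl 7-hydroxy-2,2-dimethylchroman-5-carboxylate | COC(=O)c1cc(O)cc2c1CCC(C)(C)O2 | intermediate
11 | 7-hydroxy-2,2-dimethylchroman-5-carboxylic acid | OC(=O)c1cc(O)cc2c1CCC(C)(C)O2 | intermediate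
12 | triisopropylsilyl 2,2-dimethyl-7-(triisopropylsilyloxy)chroman-5-carboxylate | CC(C)[Si](OC(=O)c1cc(O[Si](C(C)C)(C(C)C)C(C)C)cc2c1CCC(C)(C)O2)(C(C)C)C(C)C | intermediate
13 | 2,2-dimethyl-7-(triisopropylsilyloxy)chroman-5-carboxylic acid | OC(=O)c1cc(O[Si](C(C)C)(C(C)C)C(C)C)cc2c1CCC(C)(C)O2 | intermediate
14 | phloroglucinol (benzene-1,3,5-triol) | Oc1cc(O)cc(O)c1 | starting material
15 | 3,5-bis(triisopropylsilyloxy)phenol | Oc1cc(O[Si](C(C)C)(C(C)C)C(C)C)cc(O[Si](C(C)C)(C(C)C)C(C)C)c1 | intermediate
16 | 3-methylbut-2-en-1-ol | CC(C)=CCO | starting material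
17 | 1-[(3-methylbut-2-en-1-yl)oxy]-3,5-bis(triisopropylsilyloxy)benzene | CC(C)=CCOc1cc(O[Si](C(C)C)(C(C)C)C(C)C)cc(O[Si](C(C)C)(C(C)C)C(C)C)c1 | intermediate
18 | 6-(2-methylbut-3-en-2-yl)-3,5-bis(triisopropylsilyloxy)cyclohexa-2,4-dien-1-one (racemic) | C=CC(C)(C)C1C(=O)C=C(O[Si](C(C)C)(C(C)C)C(C)C)C=C1O[Si](C(C)C)(C(C)C)C(C)C | intermediate
19 | 2-(2-methylbut-3-en-2-yl)-3,5-bis(triisopropylsilyloxy)phenol | C=CC(C)(C)c1c(O)cc(O[Si](C(C)C)(C(C)C)C(C)C)cc1O[Si](C(C)C)(C(C)C)C(C)C | intermediate
20 | 2-(hydroxymethyl)-6-(2-methylbut-3-en-2-yl)-3,5-bis(triisopropylsilyloxy)phenol | C=CC(C)(C)c1c(O)c(CO)c(O[Si](C(C)C)(C(C)C)C(C)C)cc1O[Si](C(C)C)(C(C)C)C(C)C | intermediate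
21 | 2-hydroxy-3-(2-methylbut-3-en-2-yl)-4,6-bis(triisopropylsilyloxy)benzaldehyde | C=CC(C)(C)c1c(O)c(C=O)c(O[Si](C(C)C)(C(C)C)C(C)C)cc1O[Si](C(C)C)(C(C)C)C(C)C | intermediate
22 | 2,2-dimethyl-7-(triisopropylsilyloxy)chroman-5-carbonyl chloride | ClC(=O)c1cc(O[Si](C(C)C)(C(C)C)C(C)C)cc2c1CCC(C)(C)O2 | intermediate
23 | 2-formyl-6-(2-methylbut-3-en-2-yl)-3,5-bis(triisopropylsilyloxy)phenyl 2,2-dimethyl-7-(triisopropylsilyloxy)chroman-5-carboxylate | C=CC(C)(C)c1c(OC(=O)c2cc(O[Si](C(C)C)(C(C)C)C(C)C)cc3c2CCC(C)(C)O3)c(C=O)c(O[Si](C(C)C)(C(C)C)C(C)C)cc1O[Si](C(C)C)(C(C)C)C(C)C | intermediate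
24 | 2-[2,2-dimethyl-7-(triisopropylsilyloxy)chroman-5-yl]-7-(2-methylbut-3-en-2-yl)-4,6-bis(triisopropylsilyloxy)-1-benzofuran | C=CC(C)(C)c1c(O[Si](C(C)C)(C(C)C)C(C)C)cc(O[Si](C(C)C)(C(C)C)C(C)C)c2cc(-c3cc(O[Si](C(C)C)(C(C)C)C(C)C)cc4c3CCC(C)(C)O4)oc12 | intermediate
25 | 2-(7-hydroxy-2,2-dimethylchroman-5-yl)-7-(2-methylbut-3-en-2-yl)-1-benzofuran-4,6-diol | C=CC(C)(C)c1c(O)cc(O)c2cc(-c3cc(O)cc4c3CCC(C)(C)O4)oc12 | target

## Step count and least certain steps

Total: 13 steps. Longest linear sequence: 9 steps (steps 1 to 6, then 11 to 13, from 1). The second branch (steps 7 to 10, from 14) joins at step 11.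

**Step 3 (key step).** The shift may go in part to the other ortho carbon, the one between the two oxygens, giving the regioisomeric chromene, and the chromene may degrade on prolonged heating. The fallback makes the C4a–C4 bond at a halogen whose position does not depend on pericyclic regiochemistry. It sets out from 1 and 2 and comes back at 10.
- Exhaustive benzylation gives methyl 3,5-bis(benzyloxy)benzoate F1.
- Bromination (NBS, MeCN) should go to the carbon ortho to the ester and para to one ether oxygen, the position between the two ethers being shielded, and gives methyl 3,5-bis(benzyloxy)-2-bromobenzoate F2.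
- Sonogashira coupling with 2-methylbut-3-yn-2-ol (PdCl2(PPh3)2, CuI, Et3N, DMF, 80 °C) gives methyl 3,5-bis(benzyloxy)-2-(3-hydroxy-3-methylbut-1-yn-1-yl)benzoate F3.
- Hydrogenation (H2, Pd/C) saturates the alkyne and removes both benzyl groups, giving methyl 3,5-dihydroxy-2-(3-hydroxy-3-methylbutyl)benzoate F4.
- Acid-catalysed cycloetherification (TsOH, toluene, 80 °C) of the tertiary alcohol onto the only adjacent hydroxyl returns 10.

**Step 12.** The aldehyde may undergo intermolecular pinacol coupling or simple reduction before it finds the hindered ester carbonyl, and the Lewis-acidic titanium species may cleave the aryl ester. The fallback closes the same C2=C3 bond by phosphorus instead of titanium. It sets out from 21 and 22 and comes back at 24.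
- NaBH4 reduces 21 to the salicyl alcohol 20.
- PPh3·HBr in MeCN converts 20, through its readily ionised benzylic position, into [2-hydroxy-3-(2-methylbut-3-en-2-yl)-4,6-bis(triisopropylsilyloxy)benzyl]triphenylphosphonium bromide F5.
- Treatment with 22 and Et3N in toluene at reflux brings about O-acylation and intramolecular Wittig olefination of the ester carbonyl in one flask, giving 24.

**Step 9.** The ortho dienone may undergo a further Cope shift to the para carbon before it enolises. At the temperature needed, the product may also rearrange further by hydrogen transfer from the hydroxyl to the vinyl terminus, or the hydroxyl may add to the alkene. The fallback reverses the order of the two C–C bond formations so that the shift is chelation-assisted at low temperature. It sets out from 15 and 16, comes back at 21, and bypasses steps 9 and 10.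
- Magnesium-mediated ortho-formylation of 15 (MgCl2, Et3N, paraformaldehyde), whose two ortho carbons are equivalent, gives 2-hydroxy-4,6-bis(triisopropylsilyloxy)benzaldehyde F6.
- Mitsunobu etherification with 16 gives 2-[(3-methylbut-2-en-1-yl)oxy]-4,6-bis(triisopropylsilyloxy)benzaldehyde F7.
- Claisen rearrangement catalysed by Eu(fod)3 in CHCl3 at 60 to 80 °C, with the Lewis acid held between the ether and aldehyde oxygens, moves the allyl unit to the single free ortho carbon and gives 21.

**Step 11.** Acylation may stall because the hydroxyl is hydrogen-bonded and shielded by the quaternary carbon, and forcing basic conditions may cause loss or transfer of a silyl group. The fallback avoids O-acylation altogether: the C3–C3a bond is made first and the hindered oxygen closes the ring intramolecularly. It sets out from 15, 16 and 13 and comes back at 24.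
- Iodination of 15 (NIS, CH2Cl2, 0 °C) ortho to the free hydroxyl, the carbon between the two silyloxy groups being shielded on both sides, gives 2-iodo-3,5-bis(triisopropylsilyloxy)phenol F8.
- Mitsunobu etherification with 16 gives 2-iodo-1-[(3-methylbut-2-en-1-yl)oxy]-3,5-bis(triisopropylsilyloxy)benzene F9.
- Claisen rearrangement to the only free ortho carbon gives 2-iodo-6-(2-methylbut-3-en-2-yl)-3,5-bis(triisopropylsilyloxy)phenol F10.
- Separately, 13 is reduced with BH3·SMe2 to [2,2-dimethyl-7-(triisopropylsilyloxy)chroman-5-yl]methanol F11.
- Oxidation with MnO2 gives 2,2-dimethyl-7-(triisopropylsilyloxy)chroman-5-carbaldehyde F12.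
- Seyferth–Gilbert homologation with dimethyl (1-diazo-2-oxopropyl)phosphonate (K2CO3, MeOH, 0 °C) gives 5-ethynyl-2,2-dimethyl-7-(triisopropylsilyloxy)chroman F13.
- Sonogashira coupling of F10 with F13 (PdCl2(PPh3)2, CuI, Et3N, 70 °C), followed in the same flask by 5-endo addition of the hydroxyl to the metal-activated alkyne, gives 24.

## Further compounds

F1 | step 3 | methyl 3,5-bis(benzyloxy)benzoate | COC(=O)c1cc(OCc2ccccc2)cc(OCc2ccccc2)c1
F2 | step 3 | methyl 3,5-bis(benzyloxy)-2-bromobenzoate | COC(=O)c1cc(OCc2ccccc2)cc(OCc2ccccc2)c1Br
F3 | step 3 | methyl 3,5-bis(benzyloxy)-2-(3-hydroxy-3-methylbut-1-yn-1-yl)benzoate | COC(=O)c1cc(OCc2ccccc2)cc(OCc2ccccc2)c1C#CC(C)(C)O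
F4 | step 3 | methyl 3,5-dihydroxy-2-(3-hydroxy-3-methylbutyl)benzoate | COC(=O)c1cc(O)cc(O)c1CCC(C)(C)O
F5 | step 12 | [2-hydroxy-3-(2-methylbut-3-en-2-yl)-4,6-bis(triisopropylsilyloxy)benzyl]triphenylphosphonium bromide | C=CC(C)(C)c1c(O)c(C[P+](c2ccccc2)(c2ccccc2)c2ccccc2)c(O[Si](C(C)C)(C(C)C)C(C)C)cc1O[Si](C(C)C)(C(C)C)C(C)C.[Br-]
F6 | step 9 | 2-hydroxy-4,6-bis(triisopropylsilyloxy)benzaldehyde | O=Cc1c(O)cc(O[Si](C(C)C)(C(C)C)C(C)C)cc1O[Si](C(C)C)(C(C)C)C(C)C
F7 | step 9 | 2-[(3-methylbut-2-en-1-yl)oxy]-4,6-bis(triisopropylsilyloxy)benzaldehyde | CC(C)=CCOc1cc(O[Si](C(C)C)(C(C)C)C(C)C)cc(O[Si](C(C)C)(C(C)C)C(C)C)c1C=O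
F8 | step 11 | 2-iodo-3,5-bis(triisopropylsilyloxy)phenol | Oc1cc(O[Si](C(C)C)(C(C)C)C(C)C)cc(O[Si](C(C)C)(C(C)C)C(C)C)c1I
F9 | step 11 | 2-iodo-1-[(3-methylbut-2-en-1-yl)oxy]-3,5-bis(triisopropylsilyloxy)benzene | CC(C)=CCOc1cc(O[Si](C(C)C)(C(C)C)C(C)C)cc(O[Si](C(C)C)(C(C)C)C(C)C)c1I
F10 | step 11 | 2-iodo-6-(2-methylbut-3-en-2-yl)-3,5-bis(triisopropylsilyloxy)phenol | C=CC(C)(C)c1c(O)c(I)c(O[Si](C(C)C)(C(C)C)C(C)C)cc1O[Si](C(C)C)(C(C)C)C(C)C
F11 | step 11 | [2,2-dimethyl-7-(triisopropylsilyloxy)chroman-5-yl]methanol | OCc1cc(O[Si](C(C)C)(C(C)C)C(C)C)cc2c1CCC(C)(C)O2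
F12 | step 11 | 2,2-dimethyl-7-(triisopropylsilyloxy)chroman-5-carbaldehyde | O=Cc1cc(O[Si](C(C)C)(C(C)C)C(C)C)cc2c1CCC(C)(C)O2
F13 | step 11 | 5-ethynyl-2,2-dimethyl-7-(triisopropylsilyloxy)chroman | C#Cc1cc(O[Si](C(C)C)(C(C)C)C(C)C)cc2c1CCC(C)(C)O2
A1 | alternative 1 | 2-[2,2-dimethyl-7-(triisopropylsilyloxy)chroman-5-yl]-7-(2-methylbut-3-en-2-yl)-4,6-bis(triisopropylsilyloxy)-1-benzofuran | C=CC(C)(C)c1c(O[Si](C(C)C)(C(C)C)C(C)C)cc(O[Si](C(C)C)(C(C)C)C(C)C)c2cc(-c3cc(O[Si](C(C)C)(C(C)C)C(C)C)cc4c3CCC(C)(C)O4)oc12
A2 | alternative 1 | 5-{2,2-dimethoxy-1-[2-(2-methylbut-3-en-2-yl)-3,5-bis(triisopropylsilyloxy)phenoxy]ethyl}-2,2-dimethyl-7-(triisopropylsilyloxy)chroman (racemic) | COC(OC)C(Oc1cc(O[Si](C(C)C)(C(C)C)C(C)C)cc(O[Si](C(C)C)(C(C)C)C(C)C)c1C(C)(C)C=C)c1cc(O[Si](C(C)C)(C(C)C)C(C)C)cc2c1CCC(C)(C)O2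
A3 | alternative 2 | 3-[4,6-bis(tert-butyldimethylsilyloxy)-7-(2-methylbut-3-en-2-yl)-1-benzofuran-2-yl]-2-(3-methylbut-2-en-1-yl)-5-(triisopropylsilyloxy)phenol | CC(C)=CCc1c(O)cc(O[Si](C(C)C)(C(C)C)C(C)C)cc1-c1cc2c(O[Si](C)(C)C(C)(C)C)cc(O[Si](C)(C)C(C)(C)C)c(C(C)(C)C=C)c2o1
A4 | alternative 2 | 3-[4,6-bis(tert-butyldimethylsilyloxy)-7-(2-methylbut-3-en-2-yl)-1-benzofuran-2-yl]-4-(3-methylbut-2-en-1-yl)cyclobut-2-en-1-one (racemic) | CC(C)=CCC1C(=O)C=C1c1cc2c(O[Si](C)(C)C(C)(C)C)cc(O[Si](C)(C)C(C)(C)C)c(C(C)(C)C=C)c2o1
A5 | alternative 2 | (triisopropylsilyloxy)ethyne | C#CO[Si](C(C)C)(C(C)C)C(C)C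
A6 | alternative 3 | 5-bromo-7-methoxy-2,2-dimethylchroman | COc1cc(Br)c2c(c1)OC(C)(C)CC2
A7 | alternative 3 | 3-bromo-2-(hydroxymethyl)-5-methoxyphenol | COc1cc(O)c(CO)c(Br)c1
A8 | alternative 3 | 2-methylpropene | CC(C)=C
A9 | alternative 3 | 5-bromo-3-methoxy-6-methylidenecyclohexa-2,4-dien-1-one | C=C1C(=O)C=C(OC)C=C1Br
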